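**Retrosynthetic overview**
- The target is reached by desilylation of the 6,8,12,20-tetraacetate of a (12R)-tetraol whose tertiary C13-OH is masked as a silyl ether.
- C12–O and C20–O come from a double Barton nitrite relay (C–N bond formation by 1,5-hydrogen transfer) from O8α and O6β of a 6β,8α-diol, followed by oxime hydrolysis and a reagent-controlled ketone reduction that sets C12.
- The 6β,8α-diol comes from a 7α,8α-epoxy-6-ketone (C–O bonds by nucleophilic epoxidation, then directed hydride opening), which comes from the 7-en-6-one.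
- The 7-en-6-one comes from the exocyclic 8(17)-alkene by a one-flask isomerising allylic oxidation (new), and that alkene from dehydration of 13-O-silyl sclareol.
- No ring is formed: rings A and B and the C5, C9, C10 and C13 stereocentres are taken intact from (−)-sclareol (1).

Assumption: the target SMILES is read as (12R,13S)-6β,8α,12,20-tetraacetoxylabd-14-en-13-ol, which has the configuration of natural (−)-sclareol at C5, C8, C9, C10 and C13 (the C13 descriptor changes only because C12 gains oxygen).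

**Step 1**
Reactants: 1 (−)-sclareol
Product: 2 13-O-triethylsilylsclareol
Conditions: Et3SiOTf (1.05 equiv), 2,6-lutidine, CH2Cl2, −78 °C
Reagents that add atoms: triethylsilyl trifluoromethanesulfonate, CC[Si](CC)(CC)OS(=O)(=O)C(F)(F)F
Why: Silyl ether formation; the acyclic tertiary allylic 13-OH is less shielded than the ring 8α-OH (flanked by the C9 side chain), so one equivalent of silyl triflate at −78 °C is expected to mask C13-OH only, and no stereocentre is touched.

**Step 2**
Reactants: 2 13-O-triethylsilylsclareol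
Product: 3 13-(triethylsilyloxy)labda-8(17),14-diene
Conditions: SOCl2, pyridine, CH2Cl2, −78 to −30 °C
Reagents that add atoms: none
Why: Chlorosulfite E2 dehydration; the equatorial 8α leaving group has anti-periplanar hydrogens only on the C17 methyl, so the exocyclic alkene dominates, any 7-ene isomer (4) converges in the next step, and the pyridine-buffered medium spares the tertiary allylic silyl ether.

**Step 3**
Reactants: 3 13-(triethylsilyloxy)labda-8(17),14-diene
Product: 5 13-(triethylsilyloxy)labda-7,14-dien-6-one, via 7-ene 4 (not isolated)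
Conditions: Co(salen)Cl (5 mol%; salen = N,N′-bis(3,5-di-tert-butylsalicylidene)-1,2-cyclohexanediaminate), PhSiH3 (5 mol%), PhH, 22 °C, Ar; then t-BuOOH (5.5 M in decane, 6 equiv), 45 °C
Reagents that add atoms: tert-butyl hydroperoxide, CC(C)(C)OO
Why: Proposed new method: one-flask cobalt-hydride isomerising allylic oxidation — the trivalent cobalt hydride made from Co(salen)Cl and PhSiH3 transfers a hydrogen atom to the exocyclic alkene to give the tertiary C8 radical, which returns the unhindered C7 hydrogen to divalent cobalt and so moves the double bond to C7=C8 (4); after t-BuOOH is added the same cobalt salen complex shuttles between its divalent and trivalent states to give t-BuO and t-BuOO radicals that remove the allylic C6 hydrogen, cap the allyl radical at its secondary terminus as the mixed peroxide and dehydrate it (Kornblum–DeLaMare) to the 7-en-6-one, while the side-chain vinyl group has no allylic hydrogen and undergoes only degenerate hydrogen-atom transfer; the closest known reactions are the cobalt salen/silane radical isomerisation of 1,1-disubstituted alkenes and the cobalt- or rhodium-catalysed t-BuOOH allylic oxidation of cyclic trisubstituted alkenes, so far run only as separate reactions with different catalysts.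

**Step 4**
Reactants: 5 13-(triethylsilyloxy)labda-7,14-dien-6-one
Product: 6 7α,8α-epoxy-13-(triethylsilyloxy)labd-14-en-6-one
Conditions: 30% aq. H2O2, NaOH, MeOH, 0 °C
Reagents that add atoms: hydrogen peroxide, OO
Why: Weitz–Scheffer nucleophilic epoxidation; hydroperoxide anion adds to C8 from the α-face, anti to the axial C10 methyl, and the enolate closes the 7α,8α-epoxide, which puts oxygen back on C8 with the sclareol configuration (8α-O, 8β-CH3) and leaves the electron-rich vinyl group alone.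

**Step 5**
Reactants: 6 7α,8α-epoxy-13-(triethylsilyloxy)labd-14-en-6-one
Product: 8 13-(triethylsilyloxy)labd-14-ene-6β,8α-diol, via epoxy alcohol 7 (not isolated)
Conditions: NaAlH2(OCH2CH2OCH3)2, THF, −20 to 25 °C
Reagents that add atoms: none
Why: Carbonyl reduction followed by alkoxide-directed hydride opening of the 2,3-epoxy alcohol (Red-Al 1,3-diol synthesis); hydride reaches C6 from the α-face because the β-face is blocked by the syn-axial C19 and C20 methyls, giving the 6β-alkoxide (7), whose aluminium hydride delivers hydrogen to C7 from the β-face and leaves the tertiary 8α-OH.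

**Step 6**
Reactants: 8 13-(triethylsilyloxy)labd-14-ene-6β,8α-diol
Product: 9 6β,8α-bis(nitrosooxy)-13-(triethylsilyloxy)labd-14-ene
Conditions: NOCl, pyridine, −30 °C
Reagents that add atoms: nitrosyl chloride, O=NCl
Why: O-nitrosation of both hydroxyls to the bis-nitrite ester, fast at low temperature in pyridine, with no change at any stereocentre.

**Step 7**
Reactants: 9 6β,8α-bis(nitrosooxy)-13-(triethylsilyloxy)labd-14-ene
Product: 11 12,20-bis(hydroxyimino)-13-(triethylsilyloxy)labd-14-ene-6β,8α-diol, via dinitroso compound 10 (not isolated)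
Conditions: hν (365 nm), PhH, 15 °C, Ar; then i-PrOH, 60 °C
Reagents that add atoms: none
Why: Barton nitrite photolysis at both nitrites (C–N bond formation by 1,5-hydrogen transfer through six-membered transition states): the 8α-oxy radical can reach only the C12 hydrogens, the 6β-oxy radical abstracts from the 1,3-diaxial C20 methyl (C17 is deactivated by its geminal oxygen), NO recombines at carbon to give 10, and warming tautomerises both C-nitroso groups to oximes.

**Step 8**
Reactants: 11 12,20-bis(hydroxyimino)-13-(triethylsilyloxy)labd-14-ene-6β,8α-diol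
Product: 12 6β,8α-dihydroxy-12-oxo-13-(triethylsilyloxy)labd-14-en-20-al
Conditions: OHC–CO2H (50% aq.), NaOAc, THF/H2O, 25 °C
Reagents that add atoms: water, O
Why: Oxime hydrolysis by exchange (transoximation) with glyoxylic acid under buffered conditions that keep the tertiary silyl ether; it releases the C12 ketone and the C20 aldehyde, the latter closing onto the 6β-OH as a lactol.

**Step 9**
Reactants: 12 6β,8α-dihydroxy-12-oxo-13-(triethylsilyloxy)labd-14-en-20-al
Product: 14 (12R,13S)-13-(triethylsilyloxy)labd-14-ene-6β,8α,12,20-tetraol, via 12R-hydroxy lactol 13 (not isolated)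
Conditions: (S)-2-methyl-CBS-oxazaborolidine (0.3 equiv), catecholborane, PhMe, −78 to −40 °C; then NaBH4, MeOH, 0 °C
Reagents that add atoms: none
Why: Corey–Bakshi–Shibata reduction sets C12 under reagent control: the (S)-oxazaborolidine treats the quaternary C13 as the large group and gives the (12R)-alcohol whatever the relative size of the C13 methyl and vinyl groups (the (R)-catalyst is used if the facial sense proves reversed), catecholborane does not hydroborate the vinyl group, and NaBH4 then reduces the lactol through its hydroxy aldehyde form to the C20 primary alcohol.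

**Step 10**
Reactants: 14 (12R,13S)-13-(triethylsilyloxy)labd-14-ene-6β,8α,12,20-tetraol
Product: 15 (12R,13S)-6β,8α,12,20-tetraacetoxy-13-(triethylsilyloxy)labd-14-ene
Conditions: Ac2O, 4-(dimethylamino)pyridine, Et3N, PhMe, 60 °C
Reagents that add atoms: acetic anhydride, CC(=O)OC(C)=O
Why: Nucleophile-catalysed (Steglich-type) acylation of the primary, the two secondary and the tertiary 8α-hydroxyl, selective because the only other tertiary hydroxyl (C13) is masked as its silyl ether.

**Step 11**
Reactants: 15 (12R,13S)-6β,8α,12,20-tetraacetoxy-13-(triethylsilyloxy)labd-14-ene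
Product: 16 (12R,13S)-6β,8α,12,20-tetraacetoxylabd-14-en-13-ol
Conditions: HF·pyridine, THF, 0 to 25 °C
Reagents that add atoms: none
Why: Fluoride-induced silyl ether cleavage; the four acetates are stable to HF·pyridine and acetyl migration from the secondary C12 oxygen to the tertiary C13 oxygen is uphill, so the free 13-OH of the target results.

**Compound list**
1 | (−)-sclareol, (13R)-labd-14-ene-8α,13-diol (5α-H, 9α-H, 10β-CH3, 8β-CH3) | C=C[C@](C)(O)CC[C@@H]1[C@@]2(C)CCCC(C)(C)[C@@H]2CC[C@@]1(C)O | starting material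
2 | 13-O-triethylsilylsclareol (8α-OH free) | C=C[C@](C)(O[Si](CC)(CC)CC)CC[C@@H]1[C@@]2(C)CCCC(C)(C)[C@@H]2CC[C@@]1(C)O | intermediate
3 | 13-(triethylsilyloxy)labda-8(17),14-diene (exocyclic C8=C17, C13 as in sclareol) | C=C[C@](C)(O[Si](CC)(CC)CC)CC[C@@H]1[C@@]2(C)CCCC(C)(C)[C@@H]2CCC1=C | intermediate
4 | 13-(triethylsilyloxy)labda-7,14-diene (ring B C7=C8, not isolated) | C=C[C@](C)(O[Si](CC)(CC)CC)CC[C@@H]1[C@@]2(C)CCCC(C)(C)[C@@H]2CC=C1C | intermediate
5 | 13-(triethylsilyloxy)labda-7,14-dien-6-one | C=C[C@](C)(O[Si](CC)(CC)CC)CC[C@@H]1[C@@]2(C)CCCC(C)(C)[C@@H]2C(=O)C=C1C | intermediate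
6 | 7α,8α-epoxy-13-(triethylsilyloxy)labd-14-en-6-one (8β-CH3) | C=C[C@](C)(O[Si](CC)(CC)CC)CC[C@@H]1[C@@]2(C)CCCC(C)(C)[C@@H]2C(=O)[C@H]3O[C@@]13C | intermediate
7 | 7α,8α-epoxy-13-(triethylsilyloxy)labd-14-en-6β-ol (not isolated) | C=C[C@](C)(O[Si](CC)(CC)CC)CC[C@@H]1[C@@]2(C)CCCC(C)(C)[C@@H]2[C@H](O)[C@H]3O[C@@]13C | intermediate
8 | 13-(triethylsilyloxy)labd-14-ene-6β,8α-diol (6β-OH axial, 8α-OH equatorial, 8β-CH3) | C=C[C@](C)(O[Si](CC)(CC)CC)CC[C@@H]1[C@@]2(C)CCCC(C)(C)[C@@H]2[C@H](O)C[C@@]1(C)O | intermediate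
9 | 6β,8α-bis(nitrosooxy)-13-(triethylsilyloxy)labd-14-ene (bis-nitrite of 8) | C=C[C@](C)(O[Si](CC)(CC)CC)CC[C@@H]1[C@@]2(C)CCCC(C)(C)[C@@H]2[C@H](ON=O)C[C@@]1(C)ON=O | intermediate
10 | 12,20-dinitroso-13-(triethylsilyloxy)labd-14-ene-6β,8α-diol (C12 epimers, not isolated) | C=C[C@](C)(O[Si](CC)(CC)CC)C(N=O)C[C@@H]1[C@@]2(CN=O)CCCC(C)(C)[C@@H]2[C@H](O)C[C@@]1(C)O | intermediate
11 | 12,20-bis(hydroxyimino)-13-(triethylsilyloxy)labd-14-ene-6β,8α-diol (12-ketoxime and 20-aldoxime, E/Z mixtures) | C=C[C@](C)(O[Si](CC)(CC)CC)C(=NO)C[C@@H]1[C@@]2(C=NO)CCCC(C)(C)[C@@H]2[C@H](O)C[C@@]1(C)O | intermediate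
12 | 6β,8α-dihydroxy-12-oxo-13-(triethylsilyloxy)labd-14-en-20-al (drawn open; largely the 6β,20-hemiacetal) | C=C[C@](C)(O[Si](CC)(CC)CC)C(=O)C[C@@H]1[C@@]2(C=O)CCCC(C)(C)[C@@H]2[C@H](O)C[C@@]1(C)O | intermediate
13 | (12R)-6β,8α,12-trihydroxy-13-(triethylsilyloxy)labd-14-en-20-al (drawn open; lactol form, not isolated) | C=C[C@](C)(O[Si](CC)(CC)CC)[C@@H](C[C@@H]1[C@@]2(C=O)CCCC(C)(C)[C@@H]2[C@H](O)C[C@@]1(C)O)O | intermediate
14 | (12R,13S)-13-(triethylsilyloxy)labd-14-ene-6β,8α,12,20-tetraol | C=C[C@](C)(O[Si](CC)(CC)CC)[C@@H](C[C@@H]1[C@@]2(CO)CCCC(C)(C)[C@@H]2[C@H](O)C[C@@]1(C)O)O | intermediate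
15 | (12R,13S)-6β,8α,12,20-tetraacetoxy-13-(triethylsilyloxy)labd-14-ene | C=C[C@](C)(O[Si](CC)(CC)CC)[C@@H](C[C@@H]1[C@@]2(COC(C)=O)CCCC(C)(C)[C@@H]2[C@H](OC(C)=O)C[C@@]1(C)OC(C)=O)OC(C)=O | intermediate
16 | (12R,13S)-6β,8α,12,20-tetraacetoxylabd-14-en-13-ol (CNP0136817.1) | C=C[C@](C)(O)[C@@H](C[C@@H]1[C@@]2(COC(C)=O)CCCC(C)(C)[C@@H]2[C@H](OC(C)=O)C[C@@]1(C)OC(C)=O)OC(C)=O | target

**Totals**
Total step count: 11. Longest linear sequence: 11 steps (fully linear from sclareol).

**Three steps most likely to fail**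

Step 7 (double Barton relay). The 6β-oxy radical is 1,3-diaxial not only to C20 but also to the 4β-methyl (C19) and the 8β-methyl (C17). C20 is expected to win because it is clamped between four syn-axial neighbours and cannot bend away, and because C17 is deactivated, but the ratio is not secured. The tertiary 8α-oxy radical can also fragment instead of abstracting from C12. The fallback runs the two relays one after the other with known chemistry; it sets out from 6 and comes back at 15. Ketone 6 is reduced with NaBH4/CeCl3·7H2O to the epoxy alcohol 7, now isolated. NOCl/pyridine gives the 6β-nitrite F1. Photolysis at this stage, where C17 sits on the epoxide carbon out of reach and O8 is locked in the epoxide, gives the 20-oxime F2. Glyoxylic acid exchange gives the lactol aldehyde F3. NaAlH2(OCH2CH2OCH3)2 reduces the lactol and opens the epoxide under direction of the 6β-alkoxide to the 6β,8α,20-triol F4. Ac2O/pyridine at 25 °C acetylates only the secondary and primary hydroxyls, giving the 6,20-diacetate F5. NOCl/pyridine then gives the 8α-nitrite F6, whose single Barton photolysis can only reach C12 and gives the 12-oxime F7. Glyoxylic acid gives the 12-ketone F8, the (S)-oxazaborolidine/catecholborane reduction gives the (12R)-alcohol F9, and Ac2O/4-(dimethylamino)pyridine at 60 °C acetylates the 12- and 8-hydroxyls to give 15.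

Step 3 (proposed new method). The cobalt salen complex may isomerise cleanly but oxidise the hindered C6 methylene poorly, or attack C9–H and C17–H instead. The fallback uses only known chemistry and brings the C6 oxygen in by transposition instead of C–H abstraction; it sets out from 3 and comes back at 5. Alkene 3 is isomerised with Co(salen)Cl/PhSiH3 alone and the 7-ene 4 is isolated. mCPBA/NaHCO3 epoxidises the trisubstituted alkene from the α-face to the 7α,8α-epoxide F10. PhSeNa (from (PhSe)2 and NaBH4, EtOH, reflux) opens it at the secondary C7 to the 7β-phenylseleno-8α-alcohol F11. H2O2 oxidation and selenoxide syn-elimination (Sharpless–Lauer) give the 6-en-8α-ol F12. Pyridinium chlorochromate, (C5H5NH)[CrO3Cl], then effects the Babler–Dauben oxidative 1,3-transposition of this tertiary allylic alcohol to enone 5.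

Step 4 (nucleophilic epoxidation). The β,β-disubstituted, hindered enone may react slowly with alkaline peroxide, and the γ-hydrogen at C9 is base-labile. The fallback installs the C8 oxygen by conjugate borylation instead; it sets out from 5 and comes back at 8. CuCl/NaOt-Bu/1,2-bis(diphenylphosphino)benzene with bis(pinacolato)diboron and MeOH in THF adds boron to C8 from the α-face to give the 8α-boryl ketone F13. NaBO3·4H2O oxidises the C–B bond with retention to the 8α-hydroxy-6-ketone F14. Me4NBH(OAc)3 in MeCN/AcOH at −30 °C (Evans–Saksena anti-reduction, hydride delivered from the 8α-oxygen to the α-face of C6) gives the 6β,8α-diol 8.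

**Further compounds**
F1 | step 7 | 7α,8α-epoxy-6β-(nitrosooxy)-13-(triethylsilyloxy)labd-14-ene | C=C[C@](C)(O[Si](CC)(CC)CC)CC[C@@H]1[C@@]2(C)CCCC(C)(C)[C@@H]2[C@H](ON=O)[C@H]3O[C@@]13C
F2 | step 7 | 7α,8α-epoxy-6β-hydroxy-13-(triethylsilyloxy)labd-14-en-20-al oxime | C=C[C@](C)(O[Si](CC)(CC)CC)CC[C@@H]1[C@@]2(C=NO)CCCC(C)(C)[C@@H]2[C@H](O)[C@H]3O[C@@]13C
F3 | step 7 | 7α,8α-epoxy-6β-hydroxy-13-(triethylsilyloxy)labd-14-en-20-al (drawn open; 6β,20-lactol) | C=C[C@](C)(O[Si](CC)(CC)CC)CC[C@@H]1[C@@]2(C=O)CCCC(C)(C)[C@@H]2[C@H](O)[C@H]3O[C@@]13C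
F4 | step 7 | 13-(triethylsilyloxy)labd-14-ene-6β,8α,20-triol | C=C[C@](C)(O[Si](CC)(CC)CC)CC[C@@H]1[C@@]2(CO)CCCC(C)(C)[C@@H]2[C@H](O)C[C@@]1(C)O
F5 | step 7 | 6β,20-diacetoxy-13-(triethylsilyloxy)labd-14-en-8α-ol | C=C[C@](C)(O[Si](CC)(CC)CC)CC[C@@H]1[C@@]2(COC(C)=O)CCCC(C)(C)[C@@H]2[C@H](OC(C)=O)C[C@@]1(C)O
F6 | step 7 | 6β,20-diacetoxy-8α-(nitrosooxy)-13-(triethylsilyloxy)labd-14-ene | C=C[C@](C)(O[Si](CC)(CC)CC)CC[C@@H]1[C@@]2(COC(C)=O)CCCC(C)(C)[C@@H]2[C@H](OC(C)=O)C[C@@]1(C)ON=O
F7 | step 7 | 6β,20-diacetoxy-12-(hydroxyimino)-13-(triethylsilyloxy)labd-14-en-8α-ol | C=C[C@](C)(O[Si](CC)(CC)CC)C(=NO)C[C@@H]1[C@@]2(COC(C)=O)CCCC(C)(C)[C@@H]2[C@H](OC(C)=O)C[C@@]1(C)O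
F8 | step 7 | 6β,20-diacetoxy-8α-hydroxy-13-(triethylsilyloxy)labd-14-en-12-one | C=C[C@](C)(O[Si](CC)(CC)CC)C(=O)C[C@@H]1[C@@]2(COC(C)=O)CCCC(C)(C)[C@@H]2[C@H](OC(C)=O)C[C@@]1(C)O
F9 | step 7 | (12R,13S)-6β,20-diacetoxy-13-(triethylsilyloxy)labd-14-ene-8α,12-diol | C=C[C@](C)(O[Si](CC)(CC)CC)[C@@H](C[C@@H]1[C@@]2(COC(C)=O)CCCC(C)(C)[C@@H]2[C@H](OC(C)=O)C[C@@]1(C)O)O
F10 | step 3 | 7α,8α-epoxy-13-(triethylsilyloxy)labd-14-ene | C=C[C@](C)(O[Si](CC)(CC)CC)CC[C@@H]1[C@@]2(C)CCCC(C)(C)[C@@H]2C[C@H]3O[C@@]13C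
F11 | step 3 | 7β-(phenylseleno)-13-(triethylsilyloxy)labd-14-en-8α-ol | C=C[C@](C)(O[Si](CC)(CC)CC)CC[C@@H]1[C@@]2(C)CCCC(C)(C)[C@@H]2C[C@H]([Se]c3ccccc3)[C@@]1(C)O
F12 | step 3 | 13-(triethylsilyloxy)labda-6,14-dien-8α-ol | C=C[C@](C)(O[Si](CC)(CC)CC)CC[C@@H]1[C@@]2(C)CCCC(C)(C)[C@@H]2C=C[C@@]1(C)O
F13 | step 4 | 8α-(4,4,5,5-tetramethyl-1,3,2-dioxaborolan-2-yl)-13-(triethylsilyloxy)labd-14-en-6-one | C=C[C@](C)(O[Si](CC)(CC)CC)CC[C@@H]1[C@@]2(C)CCCC(C)(C)[C@@H]2C(=O)C[C@@]1(C)B3OC(C)(C)C(C)(C)O3
F14 | step 4 | 8α-hydroxy-13-(triethylsilyloxy)labd-14-en-6-one | C=C[C@](C)(O[Si](CC)(CC)CC)CC[C@@H]1[C@@]2(C)CCCC(C)(C)[C@@H]2C(=O)C[C@@]1(C)O
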